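Assumption: ring atoms are numbered C1 (ketone), C2 (CH2OH), C3 (=CH), C4 (O-isobutyryl), C5 (isopropyl), C6 (O-enoyl); read this way the target is (4S,5S,6R) with an E side-chain alkene.

Check of structures: (5R)-9 and addition anti to the silyloxy group give 10 as (1R,5R,6S). After ring opening and inversion at C4 this is the target configuration, so 9 and 10 needed no correction. The TBS group at C4 is kept and paired with a TBDPS group on the side chain so that C4 can be unmasked selectively.

## Structural features

The target is a single carbocycle, a cyclohex-2-en-1-one (C1 ketone, C2=C3), whose C2 carries a hydroxymethyl group. The remaining ring carbons C4, C5 and C6 are three contiguous stereocentres: C4 bears an isobutyrate, C5 an isopropyl group and C6 an (E)-4-hydroxy-2-methylbut-2-enoate. The C4 oxygen is cis to the isopropyl group and the C6 oxygen is trans to it. The fragile parts are the α-acyloxy ketone at C6 (epimerisable, easily hydrolysed or transacylated), the γ-acyloxy enone at C4 (ionisation or elimination across C4–C5 would aromatise the ring), the Michael-acceptor enone and two free primary allylic alcohols. The carbon skeleton is simple; the real difficulty is to place two different acyl groups on the two secondary oxygens that flank C5, with opposite relative configuration, while two primary hydroxyls end up free. The key step exploits the fact that the isopropyl methine carbon sits on C5 and that C6 is α to the C1 ketone. One extra bond from that methine carbon to C6 turns C5, C6 and CMe2 into a cyclopropane conjugated to C1, a 7,7-dimethylbicyclo[4.1.0]heptan-2-one that a carbenoid can build in one step. Reductive opening of this strained ring later returns the isopropyl group and a C1/C6 enolate that marks C6 for oxygenation, and the C4 oxygen next to C5 steers the facial course of the ring construction.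

## Logic of the disconnections

29 to 28: the O–Si bond of the side-chain ether is cut last. A non-basic desilylation is the mildest final operation for a molecule with two activated esters, and it keeps the side-chain hydroxyl masked through all acylation chemistry. The forward step must leave both esters and the enone untouched.

28 to 26 and 27: the C2–CH2OH bond is cut. C2 is the nucleophilic α-carbon of an enone under nucleophilic catalysis, so the one-carbon unit can be added last and never needs protection. The forward step must tolerate two esters and a hindered C3.

26 to 24 and 25: the C4–O bond is cut. The ring construction delivers the C4 oxygen trans to the isopropyl group, whereas the target has it cis; forming this bond by SN2 displacement with 25 corrects the configuration and installs the acyl group in one operation. The demand is clean inversion at a hindered allylic centre without elimination.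

24 to 23: the O–Si bond at C4 is restored. This only requires that the secondary silyl ether can be cleaved while the primary, more robust one on the side chain stays.

23 to 17 and 22: the acyl C–O bond at C6 is cut, which divides the molecule into ring and side chain. 17 has a single free hydroxyl, so no selectivity problem arises; the forward esterification must not epimerise C6 or isomerise the E-enoate.

22 to 21, 20, then 18 and 19: the acid is traced back through its ester and silyl ether to the C2=C3 bond of the side chain, cut as a Wittig alkene. A stabilised ylide should give the E geometry, and the two-carbon aldehyde comes from 18.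

17 to 14: the C2=C3 double bond is removed (via 15 and 16). The α,β-dehydrogenation is placed after C6 oxygenation because the C6 substituent then directs kinetic enolisation to C2. The forward step needs that regioselectivity and a hydroxyl mask that falls off on work-up.

14 to 12: the C6–O bond is cut (via 13). 12 is a regiodefined enol ether, so oxidation can only occur at C6; the oxidant must approach anti to the neighbouring isopropyl group.

12 to 10: the bond between C6 and the CMe2 carbon is re-formed (via 11). The isopropyl group and the C1/C6 enolate are the two ends of a reductively cleaved cyclopropyl ketone bond. The forward step must cleave only the exocyclic cyclopropane bond and trap the enolate before it equilibrates.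

10 to 9: the C5–C6 and C6–CMe2 bonds are cut together. This removes both rings and two stereocentres and leaves an acyclic chain with one stereocentre. The forward step must be selective for addition to the alkene and for the face anti to the silyloxy group.

9 to 6 and 7: the bond between the carbonyl carbon and the diazo carbon is cut (via 8); acylation of 7 by an activated form of 6 is the forward step, under conditions that spare the allylic silyl ether.

6 to 5, then 3 (via 4): ester hydrolysis, the O–Si bond and the carbinol C–H bond are undone in turn. The only reagent-controlled stereocentre of the route is set by enantioselective ketone reduction, and silylation must follow at once to prevent lactonisation.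

3 to 1 and 2: the bond between the ketone carbon and the alkenyl carbon is cut, giving two commercial fragments; the forward acylation must stop at the ketone.

## Other disconnections considered

Alternative 1: The cut is at C1–C2 and C2=C3, so that C2 and its carbon substituent come from triethyl phosphonoacetate A2 and the rest from the dialdehyde A1, (2R,4R)-3-isopropyl-2,4-bis(4-methoxybenzyloxy)pentanedial. In the forward step the carbanion of A2 adds to one formyl group of A1; after proton transfer the resulting phosphonate closes the ring by intramolecular Horner–Wadsworth–Emmons olefination of the other formyl group, giving the hydroxy cyclohexenecarboxylate A3.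

- In its favour: the ring, the C2=C3 alkene and the C2 carbon (as an ester) appear in one operation, so neither a dehydrogenation nor a Baylis–Hillman step is needed. On this point it is better than the chosen plan. C4, C5 and C6 already have their final relative configuration in A3, so no inversion is needed, which is also better. It avoids diazo and dissolving-metal chemistry.
- Against it: the two formyl groups of A1 are not homotopic. The central carbon carries H and isopropyl, so there is no twofold axis and the groups are diastereotopic. Only addition to the formyl group on the arm whose ether is syn to the isopropyl group leads to A3; the other direction gives a diastereomer, and nothing in A1 clearly biases the choice. A1 is an α-alkoxy aldehyde twice over and is exposed to base. The two identical ethers of A3 must later carry two different esters. The carbinol and the ester both need redox adjustment in a fixed order.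
- Comparison: structurally it converges more in the ring-forming step. Mechanistically it rests on a reversible polar addition with an unresolved group selectivity, whereas the chosen carbenoid addition is irreversible and stereospecific. In step count, the savings at C2 are likely to be spent on making A1 enantiopure and on differentiating the ethers, so no clear gain is expected.

Alternative 2: The cut is at C4–C5. The aldehyde A4, 3-[(4R,5R)-2,2-dimethyl-5-(2-methylprop-1-enyl)-1,3-dioxolan-4-yl]propanal from a tartrate ester, is activated by Me2AlCl A5. Its carbonyl carbon bonds to the alkene CH while an allylic methyl hydrogen moves to oxygen (type-one carbonyl-ene reaction), giving the all-equatorial isopropenyl cyclohexanol A6.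

- In its favour: the C1 and C6 oxygens and the absolute configuration come from the chiral pool, so neither an enantioselective catalyst nor an enol ether oxidation is needed. On securing C6 it is equal to or better than the chosen plan, and on reagent hazard it is better. The chair-like ene transition state has a well-established preference for the all-equatorial product.
- Against it: the C4 hydroxyl of A6 is trans to the C5 substituent, so the same inversion with 25 is still required (equal, no gain). The isopropenyl group needs a hydrogenation. The C1/C6 diol is released as a pair and must be differentiated, with the hindered C6 hydroxyl as the one to acylate. The allylic dioxolane oxygen sits directly on the ene component, lowers its nucleophilicity and offers A5 an ionisation pathway. C2=C3 and the hydroxymethyl group must still be added as in the chosen plan (equal).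
- Comparison: the alternative trades one catalyst-controlled centre for chiral-pool certainty, but A4 requires two different chain extensions of a symmetric diol derivative, which should make the route clearly longer than the four steps to 9.

Alternative 3: The cut is at C1–C6. The dialdehyde A7, (2S,3S)-3-[(tert-butyldimethylsilyl)oxy]-2-isopropylhexanedial, is reduced at both formyl groups by SmI2 A8 (divalent samarium); the two ketyl carbons couple to the cis-diol A9 with the C6 hydroxyl trans to the isopropyl group.

- In its favour: the C4 oxygen of A9 already has the final configuration (cis to isopropyl), so no inversion is needed; this is better than the chosen plan. The C6 oxygen arrives in the ring-closing step, which is equal to or better than a separate oxidation. No diazo compound is used.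
- Against it: the cis C4/C5 relationship in the ring corresponds to the anti aldol adduct, so an anti-selective auxiliary aldol is needed to make A7. A7 carries an epimerisable α-branched formyl group next to a β-silyloxy leaving group. Face selectivity at C6 rests on an alkyl rather than an alkoxy neighbour. The cis C1/C6 diol must be differentiated, with C1 oxidised and the more hindered C6 acylated. The silyl ether at C4 must be exchanged for the isobutyrate. The dehydrogenation and hydroxymethylation remain (equal).
- Comparison: the stereochemical logic at C4 is more direct than in the chosen plan, but the radical coupling has less predictable diastereocontrol than the substrate-controlled carbenoid addition. In step count the two plans should come out about equal up to the stage of 14.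

Key step: step 5

## Route

Step 1
Reactants: 1 methyl 4-chloro-4-oxobutanoate; 2 2-methyl-1-propenylmagnesium bromide
Product: 3 methyl 6-methyl-4-oxohept-5-enoate
Conditions: CuI (10 mol%), THF, −78 → −30 °C, 2 added slowly to 1
Reagents that add atoms: none
Why: Copper-catalysed acylation of a Grignard reagent by an acid chloride (ketone synthesis); the organocopper species reacts with the acid chloride much faster than with the ester or the β,β-disubstituted enone product, and slow addition at low temperature limits over-addition.

Step 2
Reactants: 3 methyl 6-methyl-4-oxohept-5-enoate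
Product: 5 methyl (4R)-4-[(tert-butyldimethylsilyl)oxy]-6-methylhept-5-enoate, via hydroxy ester 4 (not isolated)
Conditions: (S)-1-methyl-3,3-diphenyltetrahydro-1H,3H-pyrrolo[1,2-c][1,3,2]oxazaborole (10 mol%), BH3·SMe2 (0.7 equiv), THF, −30 °C; MeOH, volatiles off; then TBSCl, imidazole, DMF, 0 °C → rt
Reagents that add atoms: tert-butyldimethylsilyl chloride (TBSCl), CC(C)(C)[Si](C)(C)Cl
Why: Corey–Bakshi–Shibata reduction with the alkenyl group as the large ketone substituent, so the (S)-oxazaborolidine should deliver hydride to give the (R)-allylic alcohol (new stereocentre, catalyst control); silylation of crude 4 in the same operation prevents γ-lactonisation.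

Step 3
Reactants: 5 methyl (4R)-4-[(tert-butyldimethylsilyl)oxy]-6-methylhept-5-enoate
Product: 6 (4R)-4-[(tert-butyldimethylsilyl)oxy]-6-methylhept-5-enoic acid
Conditions: LiOH·H2O, THF/MeOH/H2O, 0 °C → rt; then 1 M HCl to pH 4, 0 °C
Reagents that add atoms: lithium hydroxide, [Li+].[OH-]
Why: Saponification of a methyl ester; the secondary TBS ether and the trisubstituted alkene are inert to hydroxide, and brief cold acidification to pH 4 spares the allylic silyl ether.

Step 4
Reactants: 6 (4R)-4-[(tert-butyldimethylsilyl)oxy]-6-methylhept-5-enoic acid; 7 (trimethylsilyl)diazomethane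
Product: 9 (5R)-5-[(tert-butyldimethylsilyl)oxy]-1-diazo-7-methyloct-6-en-2-one, via mixed anhydride 8 (not isolated)
Conditions: ClCO2Et, Et3N, THF, −15 °C; then 7 (2 M in hexanes), MeCN, 0 °C → rt
Reagents that add atoms: none
Why: Arndt–Eistert-type acylation of a diazomethane equivalent by a mixed carbonic anhydride; C-acylation is followed by loss of the silyl group to the carbonate leaving group, the conditions are neutral enough for the allylic silyl ether, and 7 is non-explosive but toxic by inhalation and is handled in a hood.

Step 5
Reactants: 9 (5R)-5-[(tert-butyldimethylsilyl)oxy]-1-diazo-7-methyloct-6-en-2-one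
Product: 10 (1R,5R,6S)-5-[(tert-butyldimethylsilyl)oxy]-7,7-dimethylbicyclo[4.1.0]heptan-2-one
Conditions: Cu(acac)2 (5 mol%), toluene, 90 °C, slow addition of 9 by syringe pump, high dilution
Reagents that add atoms: none
Why: Cu(acac)2 is reduced by the diazo compound to monovalent copper, which takes up 9 with loss of N2 to give an electrophilic copper carbenoid at the former diazo carbon; this carbon adds across the tethered C=CMe2 bond in a concerted but asynchronous [2+1] step, the bond to the alkene CH (ring C5–C6) running ahead of the bond to the CMe2 carbon (the temporary C6–CMe2 bond). The closest known reaction type is the copper-catalysed intramolecular cyclopropanation of unsaturated α-diazoketones to bicyclo[4.1.0]heptan-2-ones. The six-membered ring closes in a 6-exo sense with respect to the alkene (carbenoid carbon to the proximal alkene carbon), and the three-membered ring closes by the second carbenoid bond to the distal carbon, which can only give a cis ring fusion. The two new stereocentres (C1 and C6 of the bicycle) are thus fixed relative to each other by the fusion, and their sense relative to C5 of the bicycle is set by the silyloxy carbon: the Z-methyl group of the isopropylidene unit forces the carbinol C–H bond into the alkene plane (allylic 1,3-strain), the tether then lies on one face and the silyloxy group on the other, so the carbenoid should be delivered anti to the silyloxy group. The step needs chemoselectivity for cyclopropanation over 1,5 C–H insertion at the allylic, oxygen-bearing C–H and over oxonium ylide formation; copper carbenoids and an electron-rich trisubstituted alkene favour addition, and the bulky silyl group keeps the ether oxygen away from the metal. Slow addition at high dilution suppresses carbene dimerisation.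

Step 6
Reactants: 10 (1R,5R,6S)-5-[(tert-butyldimethylsilyl)oxy]-7,7-dimethylbicyclo[4.1.0]heptan-2-one
Product: 12 tert-butyl{[(1R,2R)-2-isopropyl-4-[(trimethylsilyl)oxy]cyclohex-3-en-1-yl]oxy}dimethylsilane, via lithium enolate 11 (not isolated)
Conditions: Li (2.1 equiv), NH3(l)/THF, t-BuOH (1.0 equiv), −78 °C; NH3 off; then TMSCl, Et3N, THF, −78 → 0 °C
Reagents that add atoms: chlorotrimethylsilane (TMSCl), C[Si](C)(C)Cl
Why: Dissolving-metal cleavage of a cyclopropyl ketone: the ketyl radical anion breaks the cyclopropane bond that overlaps best with the carbonyl π system, here the exocyclic bond from the ketone α-carbon (ring C6) to CMe2; a second electron and one proton then give the isopropyl group and a regiodefined lithium enolate, which is silylated on oxygen. The configuration at C5 is untouched because none of its bonds is broken, and the silyloxy group is γ to the transient carbanion and cannot be eliminated.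

Step 7
Reactants: 12 tert-butyl{[(1R,2R)-2-isopropyl-4-[(trimethylsilyl)oxy]cyclohex-3-en-1-yl]oxy}dimethylsilane
Product: 14 (2R,3R,4R)-4-[(tert-butyldimethylsilyl)oxy]-2-hydroxy-3-isopropylcyclohexan-1-one, via silyloxy ketone 13 (not isolated)
Conditions: mCPBA, NaHCO3, CH2Cl2, −20 → 0 °C; then 1 M HCl, THF, 0 °C
Reagents that add atoms: 3-chloroperoxybenzoic acid (mCPBA), OOC(=O)c1cccc(Cl)c1
Why: Rubottom oxidation: epoxidation of the silyl enol ether, ring opening and 1,4-silyl shift give the α-silyloxy ketone, whose labile TMS ether is hydrolysed on work-up while the TBS ether stays; the peracid should approach the face opposite the adjacent isopropyl group, so the new C6 hydroxyl is trans to it (substrate control), which is also the all-equatorial and thermodynamically preferred arrangement.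

Step 8
Reactants: 14 (2R,3R,4R)-4-[(tert-butyldimethylsilyl)oxy]-2-hydroxy-3-isopropylcyclohexan-1-one
Product: 17 (4R,5R,6R)-4-[(tert-butyldimethylsilyl)oxy]-6-hydroxy-5-isopropylcyclohex-2-en-1-one, via bis-silyl enol ether 15 (not isolated), via silyloxy enone 16 (not isolated)
Conditions: TMSCl (3 equiv), then LiN(iPr)2 (2.4 equiv), THF, −78 °C; then Pd(OAc)2 (1.1 equiv), MeCN, rt; then 1 M HCl, THF, 0 °C
Reagents that add atoms: none
Why: With the silyl chloride present the alkoxide is silylated first, and kinetic deprotonation then occurs at the unhindered C2 methylene because C6 is tertiary and flanked by a silyloxy group and the isopropyl-bearing carbon; Saegusa–Ito oxidation follows, in which the divalent palladium enolate undergoes β-hydride elimination toward C3, and dilute acid removes only the secondary TMS ether.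

Step 9
Reactants: 18 glycolaldehyde dimer (1,4-dioxane-2,5-diol); 19 ethyl 2-(triphenyl-λ5-phosphanylidene)propanoate
Product: 20 ethyl (2E)-4-hydroxy-2-methylbut-2-enoate
Conditions: CH2Cl2, reflux
Reagents that add atoms: none
Why: Wittig reaction of a stabilised ylide with the monomeric aldehyde released from the dimer; reversible betaine formation with stabilised ylides leads to the E trisubstituted enoate.

Step 10
Reactants: 20 ethyl (2E)-4-hydroxy-2-methylbut-2-enoate
Product: 21 ethyl (2E)-4-[(tert-butyldiphenylsilyl)oxy]-2-methylbut-2-enoate
Conditions: TBDPSCl, imidazole, DMF, 0 °C → rt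
Reagents that add atoms: tert-butyl(chloro)diphenylsilane (TBDPSCl), CC(C)(C)[Si](Cl)(c1ccccc1)c1ccccc1
Why: Standard silylation of a primary alcohol; the TBDPS group is chosen because it should outlast the later acidic cleavage of the secondary TBS ether.

Step 11
Reactants: 21 ethyl (2E)-4-[(tert-butyldiphenylsilyl)oxy]-2-methylbut-2-enoate
Product: 22 (2E)-4-[(tert-butyldiphenylsilyl)oxy]-2-methylbut-2-enoic acid
Conditions: LiOH·H2O, THF/MeOH/H2O, rt; then 1 M HCl to pH 3, 0 °C
Reagents that add atoms: lithium hydroxide, [Li+].[OH-]
Why: Saponification; the α-methyl enoate is a poor Michael acceptor for hydroxide and the primary TBDPS ether is stable to aqueous base at room temperature, so geometry and protecting group are retained.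

Step 12
Reactants: 17 (4R,5R,6R)-4-[(tert-butyldimethylsilyl)oxy]-6-hydroxy-5-isopropylcyclohex-2-en-1-one; 22 (2E)-4-[(tert-butyldiphenylsilyl)oxy]-2-methylbut-2-enoic acid
Product: 23 (1R,5R,6R)-5-[(tert-butyldimethylsilyl)oxy]-6-isopropyl-2-oxocyclohex-3-en-1-yl (2E)-4-[(tert-butyldiphenylsilyl)oxy]-2-methylbut-2-enoate
Conditions: DCC, 4-(dimethylamino)pyridine (10 mol%), CH2Cl2, 0 °C → rt
Reagents that add atoms: none
Why: Steglich esterification of the only free hydroxyl; the C6–O bond is not broken, so the configuration is retained, and the trans-diequatorial C5/C6 arrangement gives no thermodynamic drive for epimerisation under the mildly basic conditions.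

Step 13
Reactants: 23 (1R,5R,6R)-5-[(tert-butyldimethylsilyl)oxy]-6-isopropyl-2-oxocyclohex-3-en-1-yl (2E)-4-[(tert-butyldiphenylsilyl)oxy]-2-methylbut-2-enoate
Product: 24 (1R,5R,6S)-5-hydroxy-6-isopropyl-2-oxocyclohex-3-en-1-yl (2E)-4-[(tert-butyldiphenylsilyl)oxy]-2-methylbut-2-enoate
Conditions: aq. HF (48%), MeCN, 0 °C
Reagents that add atoms: none
Why: Acid-assisted fluoride cleavage of a silyl ether; under acidic conditions a TBDPS ether is cleaved far more slowly than a TBS ether, so the secondary C4 ether should go first, and esters, enone and the α-acyloxy ketone are stable to cold aqueous HF.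

Step 14
Reactants: 24 (1R,5R,6S)-5-hydroxy-6-isopropyl-2-oxocyclohex-3-en-1-yl (2E)-4-[(tert-butyldiphenylsilyl)oxy]-2-methylbut-2-enoate; 25 isobutyric acid
Product: 26 (1R,5S,6S)-6-isopropyl-5-(isobutyryloxy)-2-oxocyclohex-3-en-1-yl (2E)-4-[(tert-butyldiphenylsilyl)oxy]-2-methylbut-2-enoate
Conditions: PPh3, DIAD, toluene, 0 °C → rt
Reagents that add atoms: none
Why: Mitsunobu reaction: the alkoxyphosphonium ion at C4 is displaced by isobutyrate from the opposite face, which sets the 4S configuration (cis to isopropyl) by SN2 inversion. The electron-poor enone disfavours ionisation, SN2′ attack would have to occur at the enone α-carbon, and the C5 hydrogen is gauche to the leaving group, which disfavours anti elimination.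

Step 15
Reactants: 26 (1R,5S,6S)-6-isopropyl-5-(isobutyryloxy)-2-oxocyclohex-3-en-1-yl (2E)-4-[(tert-butyldiphenylsilyl)oxy]-2-methylbut-2-enoate; 27 formaldehyde
Product: 28 (1R,5S,6S)-3-(hydroxymethyl)-6-isopropyl-5-(isobutyryloxy)-2-oxocyclohex-3-en-1-yl (2E)-4-[(tert-butyldiphenylsilyl)oxy]-2-methylbut-2-enoate
Conditions: 27 (37% aq.), 4-(dimethylamino)pyridine (0.3 equiv), THF/H2O, rt
Reagents that add atoms: none
Why: Morita–Baylis–Hillman hydroxymethylation of a cyclic enone: the amine adds to C3, the resulting C2 enolate adds to formaldehyde and elimination of the amine restores the enone, with no co-product; no stereocentre is formed, and the α-methyl enoate of the side chain is too hindered and too poor an acceptor to compete.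

Step 16
Reactants: 28 (1R,5S,6S)-3-(hydroxymethyl)-6-isopropyl-5-(isobutyryloxy)-2-oxocyclohex-3-en-1-yl (2E)-4-[(tert-butyldiphenylsilyl)oxy]-2-methylbut-2-enoate
Product: 29 (1R,5S,6S)-3-(hydroxymethyl)-6-isopropyl-5-(isobutyryloxy)-2-oxocyclohex-3-en-1-yl (2E)-4-hydroxy-2-methylbut-2-enoate
Conditions: HF·pyridine, THF, 0 °C → rt
Reagents that add atoms: none
Why: Desilylation of a primary TBDPS ether by an acidic fluoride source over a longer time at room temperature; the non-basic medium avoids acyl migration, ester hydrolysis and epimerisation at C6.

## Compound list

1 | methyl 4-chloro-4-oxobutanoate | COC(=O)CCC(Cl)=O | starting material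
2 | 2-methyl-1-propenylmagnesium bromide | CC(C)=C[Mg]Br | starting material
3 | methyl 6-methyl-4-oxohept-5-enoate | COC(=O)CCC(=O)C=C(C)C | intermediate
4 | methyl (4R)-4-hydroxy-6-methylhept-5-enoate | COC(=O)CC[C@@H](O)C=C(C)C | intermediate
5 | methyl (4R)-4-[(tert-butyldimethylsilyl)oxy]-6-methylhept-5-enoate | COC(=O)CC[C@@H](O[Si](C)(C)C(C)(C)C)C=C(C)C | intermediate
6 | (4R)-4-[(tert-butyldimethylsilyl)oxy]-6-methylhept-5-enoic acid | OC(=O)CC[C@@H](O[Si](C)(C)C(C)(C)C)C=C(C)C | intermediate
7 | (trimethylsilyl)diazomethane | C[Si](C)(C)C=[N+]=[N-] | starting material
8 | (4R)-4-[(tert-butyldimethylsilyl)oxy]-6-methylhept-5-enoic ethyl carbonic anhydride | CCOC(=O)OC(=O)CC[C@@H](O[Si](C)(C)C(C)(C)C)C=C(C)C | intermediate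
9 | (5R)-5-[(tert-butyldimethylsilyl)oxy]-1-diazo-7-methyloct-6-en-2-one | [N-]=[N+]=CC(=O)CC[C@@H](O[Si](C)(C)C(C)(C)C)C=C(C)C | intermediate
10 | (1R,5R,6S)-5-[(tert-butyldimethylsilyl)oxy]-7,7-dimethylbicyclo[4.1.0]heptan-2-one (silyloxy group anti to the cyclopropane) | CC1(C)[C@@H]2C(=O)CC[C@@H](O[Si](C)(C)C(C)(C)C)[C@H]12 | intermediate
11 | lithium (3R,4R)-4-[(tert-butyldimethylsilyl)oxy]-3-isopropylcyclohex-1-en-1-olate | [Li+].[O-]C1=C[C@@H](C(C)C)[C@H](O[Si](C)(C)C(C)(C)C)CC1 | intermediate
12 | tert-butyl{[(1R,2R)-2-isopropyl-4-[(trimethylsilyl)oxy]cyclohex-3-en-1-yl]oxy}dimethylsilane (isopropyl and silyloxy groups trans) | C[Si](C)(C)OC1=C[C@@H](C(C)C)[C@H](O[Si](C)(C)C(C)(C)C)CC1 | intermediate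
13 | (2R,3S,4R)-4-[(tert-butyldimethylsilyl)oxy]-3-isopropyl-2-[(trimethylsilyl)oxy]cyclohexan-1-one (all substituents trans) | C[Si](C)(C)O[C@H]1C(=O)CC[C@@H](O[Si](C)(C)C(C)(C)C)[C@@H]1C(C)C | intermediate
14 | (2R,3R,4R)-4-[(tert-butyldimethylsilyl)oxy]-2-hydroxy-3-isopropylcyclohexan-1-one (all substituents trans) | O[C@H]1C(=O)CC[C@@H](O[Si](C)(C)C(C)(C)C)[C@@H]1C(C)C | intermediate
15 | tert-butyl{[(1R,2S,3R)-2-isopropyl-3,4-bis[(trimethylsilyl)oxy]cyclohex-4-en-1-yl]oxy}dimethylsilane | C[Si](C)(C)O[C@H]1C(O[Si](C)(C)C)=CC[C@@H](O[Si](C)(C)C(C)(C)C)[C@@H]1C(C)C | intermediate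
16 | (4R,5S,6R)-4-[(tert-butyldimethylsilyl)oxy]-5-isopropyl-6-[(trimethylsilyl)oxy]cyclohex-2-en-1-one | C[Si](C)(C)O[C@H]1C(=O)C=C[C@@H](O[Si](C)(C)C(C)(C)C)[C@@H]1C(C)C | intermediate
17 | (4R,5R,6R)-4-[(tert-butyldimethylsilyl)oxy]-6-hydroxy-5-isopropylcyclohex-2-en-1-one | O[C@H]1C(=O)C=C[C@@H](O[Si](C)(C)C(C)(C)C)[C@@H]1C(C)C | intermediate
18 | glycolaldehyde dimer (1,4-dioxane-2,5-diol) | OC1COC(O)CO1 | starting material
19 | ethyl 2-(triphenyl-λ5-phosphanylidene)propanoate | CCOC(=O)C(C)=P(c1ccccc1)(c1ccccc1)c1ccccc1 | starting material
20 | ethyl (2E)-4-hydroxy-2-methylbut-2-enoate | CCOC(=O)/C(C)=C/CO | intermediate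
21 | ethyl (2E)-4-[(tert-butyldiphenylsilyl)oxy]-2-methylbut-2-enoate | CCOC(=O)/C(C)=C/CO[Si](c1ccccc1)(c1ccccc1)C(C)(C)C | intermediate
22 | (2E)-4-[(tert-butyldiphenylsilyl)oxy]-2-methylbut-2-enoic acid | OC(=O)/C(C)=C/CO[Si](c1ccccc1)(c1ccccc1)C(C)(C)C | intermediate
23 | (1R,5R,6R)-5-[(tert-butyldimethylsilyl)oxy]-6-isopropyl-2-oxocyclohex-3-en-1-yl (2E)-4-[(tert-butyldiphenylsilyl)oxy]-2-methylbut-2-enoate | C/C(=C\CO[Si](c1ccccc1)(c1ccccc1)C(C)(C)C)C(=O)O[C@H]1C(=O)C=C[C@@H](O[Si](C)(C)C(C)(C)C)[C@@H]1C(C)C | intermediate
24 | (1R,5R,6S)-5-hydroxy-6-isopropyl-2-oxocyclohex-3-en-1-yl (2E)-4-[(tert-butyldiphenylsilyl)oxy]-2-methylbut-2-enoate (C4 hydroxyl trans to isopropyl) | C/C(=C\CO[Si](c1ccccc1)(c1ccccc1)C(C)(C)C)C(=O)O[C@H]1C(=O)C=C[C@@H](O)[C@@H]1C(C)C | intermediate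
25 | isobutyric acid | CC(C)C(=O)O | starting material
26 | (1R,5S,6S)-6-isopropyl-5-(isobutyryloxy)-2-oxocyclohex-3-en-1-yl (2E)-4-[(tert-butyldiphenylsilyl)oxy]-2-methylbut-2-enoate (C4 ester cis to isopropyl) | C/C(=C\CO[Si](c1ccccc1)(c1ccccc1)C(C)(C)C)C(=O)O[C@H]1C(=O)C=C[C@H](OC(=O)C(C)C)[C@@H]1C(C)C | intermediate
27 | formaldehyde | C=O | starting material
28 | (1R,5S,6S)-3-(hydroxymethyl)-6-isopropyl-5-(isobutyryloxy)-2-oxocyclohex-3-en-1-yl (2E)-4-[(tert-butyldiphenylsilyl)oxy]-2-methylbut-2-enoate | C/C(=C\CO[Si](c1ccccc1)(c1ccccc1)C(C)(C)C)C(=O)O[C@H]1C(=O)C(CO)=C[C@H](OC(=O)C(C)C)[C@@H]1C(C)C | intermediate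
29 | (1R,5S,6S)-3-(hydroxymethyl)-6-isopropyl-5-(isobutyryloxy)-2-oxocyclohex-3-en-1-yl (2E)-4-hydroxy-2-methylbut-2-enoate (CNP0254776.1) | C/C(=C\CO)C(=O)O[C@H]1C(=O)C(CO)=C[C@H](OC(=O)C(C)C)[C@@H]1C(C)C | target

## Step count and least certain steps

Total step count: 16. Longest linear sequence: 13 steps (steps 1 to 8 and 12 to 16); steps 9 to 11 prepare the side-chain acid.

Step 5 (key step). The most likely failure is diversion of the carbenoid: 1,5 insertion into the C–H bond at the silyloxy carbon, which is both allylic and α to oxygen, or dimerisation, because the allylic oxygen lowers the nucleophilicity of the alkene. Loss of facial control is less likely, since the Z-methyl group enforces the reactive conformation. The fallback avoids a free carbenoid. It sets out from 9: warming in toluene in the dark should let the diazo group add as a 1,3-dipole across the tethered alkene to give the cis-fused pyrazoline F1; irradiation then expels nitrogen and closes the cyclopropane, returning to the route at 10.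

Step 15. The most likely failure is slow catalyst addition at C3, which is shielded by the pseudo-axial C4 ester, so that hydrolysis or migration of the activated C6 ester in the aqueous amine medium overtakes hydroxymethylation. The fallback sets out from 26: iodine and pyridine in CH2Cl2 should give the 3-iodo enone F2 by the same addition–elimination pathway with irreversible trapping. A Stille coupling of F2 with (tributylstannyl)methanol, catalysed by Pd(PPh3)4 (zerovalent palladium) under neutral conditions, then returns to the route at 28.

Step 14. The most likely failure is incomplete inversion: isobutyric acid is a weakly acidic pronucleophile and C4 is flanked by the isopropyl-bearing carbon, so acylation with retention through an acyloxyphosphonium species, or elimination, may compete. The fallback separates inversion from acylation. It sets out from 24: a Mitsunobu reaction with the more acidic chloroacetic acid should give the inverted chloroacetate F3. Thiourea and NaHCO3 in ethanol remove the chloroacetyl group selectively to give the cis alcohol F4, and isobutyryl chloride with pyridine acylates it with retention, returning to the route at 26.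

Step 8. The most likely failure is enolisation on the wrong side (toward C6) or incomplete transient silylation of the hydroxyl, giving mixtures in the palladium step. The fallback avoids enolate chemistry. It sets out from 14: esterification with 22 (DCC, 4-(dimethylamino)pyridine) gives the saturated keto ester F5. Aerobic dehydrogenation of F5 catalysed by Pd(OCOCF3)2 (divalent palladium) with DMSO under O2 in acetic acid should occur at the less substituted α-methylene, returning to the route at 23 and bypassing 17.

Step 13. The most likely failure is loss of both silyl groups, or slow cleavage of the hindered secondary ether so that the primary one starts to go as well. The fallback sets out from 23: exhaustive desilylation with excess HF·pyridine gives the diol F6. The primary allylic hydroxyl of F6 is then re-silylated selectively (TBDPSCl, imidazole, −20 °C) in preference to the hindered secondary one, returning to the route at 24.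

## Further compounds

F1 | step 5 | 4-[(tert-butyldimethylsilyl)oxy]-3,3-dimethyl-3,3a,4,5,6,7a-hexahydro-7H-indazol-7-one (cis ring fusion, silyloxy group anti to the N=N bridge, 4R) | CC1(C)N=N[C@@H]2C(=O)CC[C@@H](O[Si](C)(C)C(C)(C)C)[C@H]12
F2 | step 15 | (1R,5R,6S)-3-iodo-6-isopropyl-5-(isobutyryloxy)-2-oxocyclohex-3-en-1-yl (2E)-4-[(tert-butyldiphenylsilyl)oxy]-2-methylbut-2-enoate (same spatial arrangement as 26) | C/C(=C\CO[Si](c1ccccc1)(c1ccccc1)C(C)(C)C)C(=O)O[C@H]1C(=O)C(I)=C[C@H](OC(=O)C(C)C)[C@@H]1C(C)C
F3 | step 14 | (1R,5S,6S)-5-(2-chloroacetoxy)-6-isopropyl-2-oxocyclohex-3-en-1-yl (2E)-4-[(tert-butyldiphenylsilyl)oxy]-2-methylbut-2-enoate | C/C(=C\CO[Si](c1ccccc1)(c1ccccc1)C(C)(C)C)C(=O)O[C@H]1C(=O)C=C[C@H](OC(=O)CCl)[C@@H]1C(C)C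
F4 | step 14 | (1R,5S,6S)-5-hydroxy-6-isopropyl-2-oxocyclohex-3-en-1-yl (2E)-4-[(tert-butyldiphenylsilyl)oxy]-2-methylbut-2-enoate (C4 hydroxyl cis to isopropyl) | C/C(=C\CO[Si](c1ccccc1)(c1ccccc1)C(C)(C)C)C(=O)O[C@H]1C(=O)C=C[C@H](O)[C@@H]1C(C)C
F5 | step 8 | (1R,2R,3R)-3-[(tert-butyldimethylsilyl)oxy]-2-isopropyl-6-oxocyclohexyl (2E)-4-[(tert-butyldiphenylsilyl)oxy]-2-methylbut-2-enoate | C/C(=C\CO[Si](c1ccccc1)(c1ccccc1)C(C)(C)C)C(=O)O[C@H]1C(=O)CC[C@@H](O[Si](C)(C)C(C)(C)C)[C@@H]1C(C)C
F6 | step 13 | (1R,5R,6S)-5-hydroxy-6-isopropyl-2-oxocyclohex-3-en-1-yl (2E)-4-hydroxy-2-methylbut-2-enoate | C/C(=C\CO)C(=O)O[C@H]1C(=O)C=C[C@@H](O)[C@@H]1C(C)C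
A1 | alternative 1 | (2R,4R)-3-isopropyl-2,4-bis(4-methoxybenzyloxy)pentanedial | O=C[C@H](OCc1ccc(OC)cc1)C(C(C)C)[C@@H](OCc1ccc(OC)cc1)C=O
A2 | alternative 1 | triethyl phosphonoacetate | CCOC(=O)CP(=O)(OCC)OCC
A3 | alternative 1 | ethyl 6-hydroxy-4-isopropyl-3,5-bis(4-methoxybenzyloxy)cyclohex-1-ene-1-carboxylate (3,4-cis, 4,5-trans, 5,6-trans) | COc1ccc(CO[C@H]2[C@H](O)C(C(=O)OCC)=C[C@H](OCc3ccc(OC)cc3)[C@@H]2C(C)C)cc1
A4 | alternative 2 | 3-[(4R,5R)-2,2-dimethyl-5-(2-methylprop-1-enyl)-1,3-dioxolan-4-yl]propanal | O=CCC[C@H]1OC(C)(C)O[C@@H]1C=C(C)C
A5 | alternative 2 | dimethylaluminium chloride, Me2AlCl | C[Al](C)Cl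
A6 | alternative 2 | 4-hydroxy-3-isopropenylcyclohexane-1,2-diol 1,2-acetonide (all ring substituents equatorial) | CC1(C)O[C@H]2[C@H](O1)CC[C@@H](O)[C@@H]2C(C)=C
A7 | alternative 3 | (2S,3S)-3-[(tert-butyldimethylsilyl)oxy]-2-isopropylhexanedial | O=C[C@@H](C(C)C)[C@@H](O[Si](C)(C)C(C)(C)C)CCC=O
A8 | alternative 3 | samarium diiodide, SmI2 | I[Sm]I
A9 | alternative 3 | 4-[(tert-butyldimethylsilyl)oxy]-3-isopropylcyclohexane-1,2-diol (1,2-cis diol, 2,3-trans, 3,4-cis) | O[C@H]1[C@@H](O)CC[C@H](O[Si](C)(C)C(C)(C)C)[C@@H]1C(C)C
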